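The data were generated by integration with made-up constants, and the scatter is random.

**Small portions.** A small charge of Z, a quarter of 1.1 M, went into the flask every 8.0 min, so on average the Z was in from 12.0 min onward.

in all of them: Z 1.1 M (in portions, 4)

| charge | G | remark | time |
|---|---|---|---|
| Saturday's | 2.4 M | run made earlier; portions every 8.0 min |  |
| flask | 1.21 M | the portions of Z follow each other after 8.0 min, the first at the start | 4.0 h |

Saturday's run (percent of the Z charged)

| time / min | X / % | E / % |
|---|---|---|
| 6.00 | 0.9 | 0.3 |
| 20.0 | 0 | 3.0 |
| 30.0 | 0.1 | 4.8 |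
| 50.0 | 2.0 | 7.6 |
| 80.0 | 7.2 | 11.9 |

(scatter of a reading: 0.5 percentage points)

* how much X the flask holds at 4.0 h, in percent of the Z charged
* how much E the flask holds at 4.0 h, in percent of the Z charged
* how much D the flask holds at 4.0 h, in percent of the Z charged
* concentration of G at 4.0 h, in M

- X is meant together with its J
- the earlier runs were read with a standard deviation of 0.5 percentage points
- on the list of suspects stand: G + X <-> J; X <-> Q; E <-> L; Z -> E; G + E -> X; E <-> D

**Making rate.** I followed rates, not amounts. On Saturday X and E together held 19.1% at 80.0 min, and taking Z to E as first order, I read from this a constant of 0.00312 min⁻¹. I took the flask's making of E to start at that constant times c(Z) and to sink with c(Z), to a factor of 0.491 by 4.0 h.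

**Pickup rate.** While c(G) holds, G + E to X is pseudo-first-order in E. Saturday's X at 80.0 min, divided by the area under its E readings, gave 0.0150 min⁻¹. The flask's c(G) is 0.504 times Saturday's, so I started its pickup constant at 0.00757 min⁻¹.

**Handover ratio.** The making constant over the pickup constant, 0.412, I called the handover ratio: it is the c(E)/c(Z) at which E is used as fast as it is made, and it rises as c(G) falls. For two first-order steps I put that crossing at 3.52 h, before 4.0 h.

**The result.** The forecast, on “Consecutive first-order kinetics”, said X 25%, E 20%, D 4% and G 0.92 M. The flask gave X 17.2%, E 22.7%, D 7.36% and G 0.879 M.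

    G + X ⇌ J, settled at all times (K = 1.90 M⁻¹)
    X ⇌ Q (K = 0.410, k = 0.0130 min⁻¹)
    E ⇌ L (K = 0.260, k = 0.00280 min⁻¹)
    Z → E (k = 0.00340 min⁻¹)
    G + E → X (k = 0.00520 M⁻¹ min⁻¹)
    E ⇌ D (K = 0.350, k = 0.00850 min⁻¹)

**Late handover.** At 4.0 h the flask's c(E)/c(Z) was 0.492, under a handover ratio of 0.567 at that c(G), and E was being made 1.19 times as fast as it was used, each step taken net. The time allowed is the main reason for the flask's X of 17.2%: the same flask at 40.0 h holds 63.9%, which is 47 percentage points more. The flask read at 15 h had passed the crossing, with c(E)/c(Z) at 4.19 against a handover ratio of 1.54, and X stood at 49.5%.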